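I began with what was left of the rate. In the gamma run Zc crept from 13.0 % at 4.00 d to 15.8 % at 8.00 d, while in the alpha run it still climbed from 37.9 % at 6.00 d to 47.0 % at 8.00 d. Gamma held more Zd than Za, alpha less, so I took Zd to bind Za one to one, with Za the limiting reagent of that poisoning in gamma.

in all of them: Za 0.01 mol%
- theta: Zb 0.10 M; Zd 14 µM; run made earlier
- alpha: Zb 0.40 M; Zd 14 µM; run made earlier
- gamma: Zb 0.20 M; Zd 28 µM; run made earlier
- flask: Zb 0.20 M; Zd 14 µM

| run | time / d | Zc / % | Zb / % |
|---|---|---|---|
| theta | 1.67 | 6.2 | 94.0 |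
| theta | 3.00 | 6.6 | 91.6 |
| theta | 5.00 | 10.7 | 90.4 |
| theta | 6.00 | 12.3 | 87.6 |
| theta | 8.00 | 13.4 | 86.8 |
| alpha | 0.625 | 6.2 | 93.8 |
| alpha | 2.08 | 18.1 | 81.6 |
| alpha | 4.00 | 29.0 | 72.0 |
| alpha | 6.00 | 37.9 | 61.4 |
| alpha | 8.00 | 47.0 | 52.3 |
| gamma | 0.625 | 4.3 | 96.1 |
| gamma | 1.25 | 9.2 | 93.9 |
| gamma | 2.50 | 10.4 | 90.0 |
| gamma | 4.00 | 13.0 | 88.4 |
| gamma | 8.00 | 15.8 | 84.4 |

(scatter of a reading: 1 percentage point)

- apparent order in Za when 5.0 % of the Zb are converted (percent change of the rate of making Zc for one percent more Za charged)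
- factor on the rate of making Zc when 5.0 % of the Zb are converted if Za is charged twice over

- the numbers in the tables scatter with a standard deviation of 1 percentage point

Free Za both makes Zc and consumes Zd, so I expected cZd to fall exponentially with conversion, whatever the Za charge. Gamma's last reading, divided by the logarithm of cZd charged over cZd remaining once the Za is bound, gave 12.6 %: this is the poison span, the conversion of Zb over which cZd falls by a factor e.

The flask charges 20.0 µM of Za, and at 5.0 % conversion the span takes a toll of 4.58 µM. With the rate proportional to the Za charge minus this toll, I got an order of 1.30 and a doubling factor of 2.30.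

But the toll rests on one reading. Theta gave a span of 10.7 %, which moves the order to 1.35; I kept gamma's span, since gamma has the flask's cZb of 0.20 M.

Does a toll that ignores the charge survive in alpha? There the span leaves 2.40 % of the Zd at 8.00 d, so the late rate per Zb left should be 0.658 of the first. The readings give 0.823, a gap I accepted with 1 point of scatter on a first reading of 6.2 %.

The forecast, which called Zd “a slow, near-stoichiometric poison of Za”, stood a little above my reckoning, at 1.4 and 2.4. The flask gave 1.3 and 2.27.

    Zb + Za ⇌ Zf (K = 3.10 M⁻¹, k = 1.30 × 10⁵ M⁻¹ h⁻¹)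
    Zf → Za + Zc (k = 82.0 h⁻¹)
    Za + Zd ⇌ Zg (K = 6.30 × 10⁶ M⁻¹, k = 1400 M⁻¹ h⁻¹)
    Za ⇌ Ze (K = 0.600, k = 0.00470 h⁻¹)

In the flask at 3.15 d, the forward half-life of Zd through binding to Za was 3.3 d, shorter than the 6.1 d of Za passing forward into Ze. At 20.3 % Zc my span of 12.6 % gave 20.0 % of the Zd remaining, whereas the flask held 29.5 % at 5.00 d, a span of 16.6 %, with 49.3 % of the catalyst as Zg and 12.7 % as Ze.

The numbers in the tables were generated by integration for an exercise; scatter was added.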